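**Plan**

Elemane numbering is used; unprimed atoms belong to unit A (the butenolide half), primed atoms to unit B (the saturated lactone half).
Cuts: the unit A butenolide at O–C12 and at C7=C11, then C13–C13', then C11'=C13', O–C12' and C7'–C11' of the unit B lactone, and last the cyclobutane bond of two 4-vinylverbanones.
Enabling feature: the butenolide ring (C7, C8, O, C12, C11) sits on a cyclohexane whose C8 is separated from the quaternary C10 only by the CH2 group C9. A C8 ketone therefore enolises only towards C7, and C11 can be the keto carbon of a 2-oxo ester chain C12–C11–C13–C13' hanging from C11' of the unit B lactone.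
Forward order: each cyclohexane is released from one verbenone enantiomer; the unit B lactone ring is closed (O–C12'), methylenated and extended by a Michael addition; the halves are joined at C7–C11; the unit A butenolide is closed last through O–C12.
Stereochemistry: C5'/C10' come from (1R,5R)-verbenone and C5/C10 from (1S,5S)-verbenone (bridgehead kept, cuprate anti to the CMe2 bridge). C7' is set by equilibration, C8' by equatorial hydride delivery, C11' by convex-face protonation, and C8 by a final thermodynamic epimerisation.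

Key step: step 15

Assumption: both verbenone enantiomers are used in high enantiomeric purity (commercial material, upgraded if needed, or from α-pinene of high ee); residual antipode would show up later as a separable diastereomer of the dimer.
Abbreviation: Lac = (3S,3aR,5S,6S,7aR)-6-methyl-2-oxo-5-(prop-1-en-2-yl)-6-vinyloctahydro-1-benzofuran-3-yl, the unit B lactone bonded through C11'.

**Route**

Step 1
Reactants: 1 (1R,5R)-(+)-verbenone; 2 vinylmagnesium bromide
Product: 3 (1R,4S,5S)-4,6,6-trimethyl-4-vinylbicyclo[3.1.1]heptan-2-one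
Conditions: CH2=CHMgBr (1.5 equiv), CuBr·SMe2 (10 mol%), THF, −40 to 0 °C; sat. aq. NH4Cl
Reagents that add atoms: none
Why: Copper-catalysed conjugate addition of a Grignard reagent (a vinylcuprate of monovalent copper is the carrier) to the β,β-disubstituted enone; the reagent reaches C4 from the face of the CH2 bridge, away from the gem-dimethyl bridge, so the new quaternary centre (the later C10') should form as one diastereomer with methyl syn and vinyl anti to CMe2, and protonation on work-up gives the ketone.

Step 2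
Reactants: 3 (1R,4S,5S)-4,6,6-trimethyl-4-vinylbicyclo[3.1.1]heptan-2-one
Product: 4 (4S,5S)-5-methyl-4-(prop-1-en-2-yl)-5-vinylcyclohex-1-en-1-yl acetate
Conditions: BF3·OEt2, Zn(OAc)2, Ac2O, 0 °C to rt
Reagents that add atoms: acetic anhydride, CC(=O)OC(C)=O
Why: Lewis-acid-mediated cyclobutane fragmentation of a verbanone-type ketone: activation of the carbonyl breaks the strained bond between the α-bridgehead and CMe2, the enol side is captured as the regiodefined enol acetate, and the tertiary cation loses a methyl proton to give the isopropenyl group, the two stereocentres remaining untouched.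

Step 3
Reactants: 4 (4S,5S)-5-methyl-4-(prop-1-en-2-yl)-5-vinylcyclohex-1-en-1-yl acetate
Product: 5 (3S,4S)-3-methyl-4-(prop-1-en-2-yl)-3-vinylcyclohexan-1-one
Conditions: K2CO3, MeOH, 0 °C to rt
Reagents that add atoms: none
Why: Base-catalysed methanolysis (transesterification) of the enol acetate followed by ketonisation; neither stereocentre is α to the carbonyl, so nothing can epimerise.

Step 4
Reactants: 5 (3S,4S)-3-methyl-4-(prop-1-en-2-yl)-3-vinylcyclohexan-1-one; 6 ethyl bromoacetate
Product: 9 ethyl 2-[(1R,4S,5S)-4-methyl-2-oxo-5-(prop-1-en-2-yl)-4-vinylcyclohexyl]acetate, via lithium enolate 7 (not isolated), via keto ester epimer mixture 8 (not isolated)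
Conditions: LiN(i-Pr)2 (LDA), THF, −78 °C; 6, DMPU, −78 to −20 °C; then NaOEt (cat.), EtOH, rt
Reagents that add atoms: none
Why: Kinetic enolate alkylation: the lithium amide deprotonates C7' and not the neopentylic C9' next to the quaternary C10', the enolate is C-alkylated by the bromoacetate (SN2), and ethoxide then equilibrates the α-centre C7' to the epimer with the equatorial side chain, 1,3-cis to the equatorial isopropenyl group.

Step 5
Reactants: 9 ethyl 2-[(1R,4S,5S)-4-methyl-2-oxo-5-(prop-1-en-2-yl)-4-vinylcyclohexyl]acetate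
Product: 11 (3aR,5S,6S,7aR)-6-methyl-5-(prop-1-en-2-yl)-6-vinylhexahydro-1-benzofuran-2(3H)-one, via lithium alkoxide 10 (not isolated)
Conditions: LiBH(s-Bu)3 (L-Selectride), THF, −78 °C to rt; then 1 M HCl
Reagents that add atoms: none
Why: Diastereoselective ketone reduction with a bulky borohydride followed by translactonisation: hydride approaches C8' from the equatorial side because the axial path is blocked by the syn-axial C10' methyl, and the resulting axial alkoxide, cis to the neighbouring equatorial CH2CO2Et arm, closes the cis-fused γ-lactone with loss of ethoxide.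

Step 6
Reactants: 11 (3aR,5S,6S,7aR)-6-methyl-5-(prop-1-en-2-yl)-6-vinylhexahydro-1-benzofuran-2(3H)-one
Product: 13 (3aR,5S,6S,7aR)-3-[(dimethylamino)methyl]-6-methyl-5-(prop-1-en-2-yl)-6-vinylhexahydro-1-benzofuran-2(3H)-one, via lactone lithium enolate 12 (not isolated)
Conditions: LiN(i-Pr)2, THF, −78 °C; CH2=NMe2+ I−, −78 °C to rt
Reagents that add atoms: dimethyl(methylidene)ammonium iodide, C=[N+](C)C.[I-]
Why: Mannich reaction of the lactone lithium enolate with the preformed iminium salt, which brings in C13' as an aminomethyl group; the configuration of the new centre C11' is irrelevant because it becomes sp2 in step 7.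

Step 7
Reactants: 13 (3aR,5S,6S,7aR)-3-[(dimethylamino)methyl]-6-methyl-5-(prop-1-en-2-yl)-6-vinylhexahydro-1-benzofuran-2(3H)-one
Product: 15 (3aR,5S,6S,7aR)-6-methyl-3-methylidene-5-(prop-1-en-2-yl)-6-vinylhexahydro-1-benzofuran-2(3H)-one, via ammonium iodide 14 (not isolated)
Conditions: MeI, MeOH, rt; then sat. aq. NaHCO3, CH2Cl2, rt
Reagents that add atoms: none
Why: Exhaustive N-methylation to the quaternary ammonium salt and base-induced β-elimination of trimethylamine (Hofmann-type, E1cB through the lactone enolate) to the α-methylene lactone.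

Step 8
Reactants: 16 allyl acetate; 17 diethyl oxalate
Product: 19 4-allyl 1-ethyl 2-oxobutanedioate, via allyl acetate lithium enolate 18 (not isolated)
Conditions: LiN(i-Pr)2, THF, −78 °C; 17 (1.2 equiv), −78 to 0 °C; 1 M HCl
Reagents that add atoms: none
Why: Crossed Claisen condensation: the ester enolate acylates the non-enolisable oxalate, and deprotonation of the acidic β-keto ester product by the released ethoxide drives the reaction; the allyl ester is placed on the carboxyl group that is to be removed later.

Step 9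
Reactants: 15 (3aR,5S,6S,7aR)-6-methyl-3-methylidene-5-(prop-1-en-2-yl)-6-vinylhexahydro-1-benzofuran-2(3H)-one; 19 4-allyl 1-ethyl 2-oxobutanedioate
Product: 20 4-allyl 1-ethyl 2-oxo-3-(Lac-methyl)butanedioate
Conditions: 19 (1.5 equiv), Cs2CO3 (10 mol%), MeCN, 0 °C to rt
Reagents that add atoms: none
Why: Base-catalysed Michael addition of the soft oxalacetate carbanion to C13' of the α-methylene lactone; the lactone enolate should be protonated by the acidic donor from the convex face of the cis-fused bicycle (the face of H7' and H8'), which sets C11' as S with the new chain on the concave face, and the carbonate is far too weak to re-enolise the saturated lactone.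

Step 10
Reactants: 20 4-allyl 1-ethyl 2-oxo-3-(Lac-methyl)butanedioate
Product: 22 ethyl 2-oxo-4-Lac-butanoate, via β-keto acid 21 (not isolated)
Conditions: Pd(PPh3)4 (5 mol%), HCO2H, Et3N, THF, rt
Reagents that add atoms: none
Why: Tsuji–Trost-type deallylation with decarboxylation: zerovalent palladium ionises the allyl ester to a π-allylpalladium carboxylate, formate reduces the allyl unit to propene, and the β-keto acid loses CO2 at room temperature under essentially neutral conditions that leave the ethyl 2-oxo ester, the lactone and C11' alone.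

Step 11
Reactants: 23 (1S,5S)-(−)-verbenone; 2 vinylmagnesium bromide
Product: 24 (1S,4R,5R)-4,6,6-trimethyl-4-vinylbicyclo[3.1.1]heptan-2-one
Conditions: CH2=CHMgBr (1.5 equiv), CuBr·SMe2 (10 mol%), THF, −40 to 0 °C; sat. aq. NH4Cl
Reagents that add atoms: none
Why: The same copper-catalysed conjugate addition as in step 1 on the antipodal enone, again anti to the gem-dimethyl bridge, which sets the quaternary centre that becomes C10 of unit A.

Step 12
Reactants: 24 (1S,4R,5R)-4,6,6-trimethyl-4-vinylbicyclo[3.1.1]heptan-2-one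
Product: 25 (4R,5R)-5-methyl-4-(prop-1-en-2-yl)-5-vinylcyclohex-1-en-1-yl acetate
Conditions: BF3·OEt2, Zn(OAc)2, Ac2O, 0 °C to rt
Reagents that add atoms: acetic anhydride, CC(=O)OC(C)=O
Why: The same Lewis-acid-mediated cyclobutane fragmentation as in step 2, giving the enol acetate and the isopropenyl group without touching the two stereocentres.

Step 13
Reactants: 25 (4R,5R)-5-methyl-4-(prop-1-en-2-yl)-5-vinylcyclohex-1-en-1-yl acetate
Product: 26 (3R,4R)-3-methyl-4-(prop-1-en-2-yl)-3-vinylcyclohexan-1-one
Conditions: K2CO3, MeOH, 0 °C to rt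
Reagents that add atoms: none
Why: Methanolysis of the enol acetate and ketonisation, as in step 3, with no epimerisable centre present.

Step 14
Reactants: 26 (3R,4R)-3-methyl-4-(prop-1-en-2-yl)-3-vinylcyclohexan-1-one
Product: 28 trimethyl{[(4R,5R)-5-methyl-4-(prop-1-en-2-yl)-5-vinylcyclohex-1-en-1-yl]oxy}silane, via lithium enolate 27 (not isolated)
Conditions: LiN(i-Pr)2, THF, −78 °C; Me3SiCl, Et3N, −78 to 0 °C
Reagents that add atoms: chlorotrimethylsilane, C[Si](C)(C)Cl
Why: Kinetic enolate formation and O-silylation: deprotonation occurs at C7, away from the neopentylic C9, and trapping with the chlorosilane fixes the C7=C8 enol ether needed for the coupling.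

Step 15
Reactants: 22 ethyl 2-oxo-4-Lac-butanoate; 28 trimethyl{[(4R,5R)-5-methyl-4-(prop-1-en-2-yl)-5-vinylcyclohex-1-en-1-yl]oxy}silane
Product: 29 ethyl 2-hydroxy-2-[(4R,5R)-4-methyl-2-oxo-5-(prop-1-en-2-yl)-4-vinylcyclohexyl]-4-Lac-butanoate (epimers at the two new centres)
Conditions: TiCl4 (1.1 equiv), CH2Cl2, −78 °C; aqueous work-up
Reagents that add atoms: none
Why: Mukaiyama aldol addition: TiCl4 chelates the 1,2-dicarbonyl unit of 22, the enol ether carbon C7 of 28 attacks the activated keto carbon C11, chloride removes the silyl group and the titanium aldolate is protonated on work-up. The closest known reaction type is the TiCl4-mediated addition of ketone silyl enol ethers to pyruvate-type 2-oxo esters. No ring closes here; the C7–C11 bond only joins the two halves, and the butenolide ring is closed afterwards through O–C12. The two new stereocentres C7 and C11 form without control and need none, because both become sp2 in step 16. The step needs regioselectivity for C7 over C9, which is fixed by the position of the enol ether double bond made in step 14, and chemoselectivity for the C11 ketone over the ethyl ester, the saturated lactone and the four alkenes, which rests on chelate activation of the keto group and on the much higher nucleophilicity of the silyl enol ether at −78 °C.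

Step 16
Reactants: 29 ethyl 2-hydroxy-2-[(4R,5R)-4-methyl-2-oxo-5-(prop-1-en-2-yl)-4-vinylcyclohexyl]-4-Lac-butanoate
Product: 31 ethyl 2-[(4R,5R)-4-methyl-2-oxo-5-(prop-1-en-2-yl)-4-vinylcyclohexylidene]-4-Lac-butanoate (E/Z mixture), via mesylate 30 (not isolated)
Conditions: MsCl, Et3N (excess), DMAP (cat.), CH2Cl2, 0 °C to rt
Reagents that add atoms: none
Why: Sulfene-type mesylation of the tertiary C11 hydroxyl followed by amine-induced E1cB elimination through the C8 ketone enolate, which can place the double bond only between C7 and C11 and avoids the acid that would endanger the isopropenyl groups; the C7 and C11 stereocentres disappear and the mixture of alkene geometries is dealt with in step 17.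

Step 17
Reactants: 31 ethyl 2-[(4R,5R)-4-methyl-2-oxo-5-(prop-1-en-2-yl)-4-vinylcyclohexylidene]-4-Lac-butanoate
Product: 33 (5R,6R)-7a-hydroxy-6-methyl-3-(2-Lac-ethyl)-5-(prop-1-en-2-yl)-6-vinyl-5,6,7,7a-tetrahydro-1-benzofuran-2(4H)-one (both C8 epimers), via dilithium dicarboxylate 32 (not isolated)
Conditions: LiOH, THF–H2O, 0 °C to rt; then 1 M HCl to pH 2, rt
Reagents that add atoms: lithium hydroxide, [Li+].[OH-]
Why: Ester hydrolysis with neighbouring-group participation: in the Z isomer the hydrate anion of the C8 ketone attacks the adjacent C12 ester, hydroxide-mediated γ-deprotonation at C13 should interconvert the E and Z esters so that both drain into the Z keto carboxylate, and acidification closes the pseudoacid ring at C8 and re-closes the unit B lactone, which hydroxide opens without risk to C11' because a carboxylate is not enolised.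

Step 18
Reactants: 33 (5R,6R)-7a-hydroxy-6-methyl-3-(2-Lac-ethyl)-5-(prop-1-en-2-yl)-6-vinyl-5,6,7,7a-tetrahydro-1-benzofuran-2(4H)-one
Product: 35 (5R,6R,7aS)-6-methyl-3-(2-Lac-ethyl)-5-(prop-1-en-2-yl)-6-vinyl-5,6,7,7a-tetrahydro-1-benzofuran-2(4H)-one (the C8 epimer of the target), via sodium hydroxy carboxylate 34 (not isolated)
Conditions: NaBH4, EtOH, 0 °C to rt; then 1 M HCl to pH 2, rt
Reagents that add atoms: none
Why: Borohydride reduction of the ring-opened keto carboxylate form of the pseudoacid (1,2-addition at the C8 ketone) followed by acid lactonisation of the Z hydroxy acid; hydride should enter equatorially, away from the syn-axial C10 methyl, so the 8S epimer with C8–O cis to that methyl is expected to predominate, and any 8R product is simply carried on.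

Step 19
Reactants: 35 (5R,6R,7aS)-6-methyl-3-(2-Lac-ethyl)-5-(prop-1-en-2-yl)-6-vinyl-5,6,7,7a-tetrahydro-1-benzofuran-2(4H)-one
Product: 36 (5R,6R,7aR)-6-methyl-3-(2-Lac-ethyl)-5-(prop-1-en-2-yl)-6-vinyl-5,6,7,7a-tetrahydro-1-benzofuran-2(4H)-one (CNP0332736.1)
Conditions: DBU (0.2 equiv), toluene, rt, under argon
Reagents that add atoms: none
Why: Base-mediated epimerisation of a butenolide γ-carbon: DBU reversibly removes H8 to give the 2-furanolate and reprotonation under thermodynamic control should return the epimer with the equatorial C8–O bond trans to the axial C10 methyl, the only one in which the planar butenolide fits the chair, while the C11' hydrogen of the saturated lactone is many pK units less acidic and stays untouched and oxygen is excluded to prevent autoxidation of the furanolate.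

**Compound list**

1 | (1R,5R)-(+)-verbenone, (1R,5R)-4,6,6-trimethylbicyclo[3.1.1]hept-3-en-2-one | O=C1C=C(C)[C@H]2C[C@@H]1C2(C)C | starting material
2 | vinylmagnesium bromide | C=C[Mg]Br | starting material
3 | (1R,4S,5S)-4,6,6-trimethyl-4-vinylbicyclo[3.1.1]heptan-2-one | O=C1C[C@@](C)(C=C)[C@H]2C[C@@H]1C2(C)C | intermediate
4 | (4S,5S)-5-methyl-4-(prop-1-en-2-yl)-5-vinylcyclohex-1-en-1-yl acetate | CC(=O)OC1=CC[C@@H](C(C)=C)[C@](C)(C=C)C1 | intermediate
5 | (3S,4S)-3-methyl-4-(prop-1-en-2-yl)-3-vinylcyclohexan-1-one | O=C1C[C@@](C)(C=C)[C@H](C(C)=C)CC1 | intermediate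
6 | ethyl bromoacetate | CCOC(=O)CBr | starting material
7 | lithium enolate of 5 (C7'=C8', not isolated) | [Li]OC1=CC[C@@H](C(C)=C)[C@](C)(C=C)C1 | intermediate
8 | ethyl 2-[(4S,5S)-4-methyl-2-oxo-5-(prop-1-en-2-yl)-4-vinylcyclohexyl]acetate, mixture of C1 epimers (not isolated) | O=C1C[C@@](C)(C=C)[C@H](C(C)=C)CC1CC(=O)OCC | intermediate
9 | ethyl 2-[(1R,4S,5S)-4-methyl-2-oxo-5-(prop-1-en-2-yl)-4-vinylcyclohexyl]acetate | O=C1C[C@@](C)(C=C)[C@H](C(C)=C)C[C@@H]1CC(=O)OCC | intermediate
10 | lithium (1R,2R,4S,5S)-2-(2-ethoxy-2-oxoethyl)-5-methyl-4-(prop-1-en-2-yl)-5-vinylcyclohexan-1-olate (not isolated) | [Li]O[C@@H]1C[C@@](C)(C=C)[C@H](C(C)=C)C[C@@H]1CC(=O)OCC | intermediate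
11 | (3aR,5S,6S,7aR)-6-methyl-5-(prop-1-en-2-yl)-6-vinylhexahydro-1-benzofuran-2(3H)-one | C1C(=O)O[C@@H]2C[C@@](C)(C=C)[C@H](C(=C)C)C[C@H]12 | intermediate
12 | lithium enolate of lactone 11 (not isolated) | C1=C(O[Li])O[C@@H]2C[C@@](C)(C=C)[C@H](C(=C)C)C[C@H]12 | intermediate
13 | (3aR,5S,6S,7aR)-3-[(dimethylamino)methyl]-6-methyl-5-(prop-1-en-2-yl)-6-vinylhexahydro-1-benzofuran-2(3H)-one, C3 unassigned | CN(C)CC1C(=O)O[C@@H]2C[C@@](C)(C=C)[C@H](C(=C)C)C[C@H]12 | intermediate
14 | trimethylammoniomethyl lactone iodide from 13 (not isolated) | C[N+](C)(C)CC1C(=O)O[C@@H]2C[C@@](C)(C=C)[C@H](C(=C)C)C[C@H]12.[I-] | intermediate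
15 | (3aR,5S,6S,7aR)-6-methyl-3-methylidene-5-(prop-1-en-2-yl)-6-vinylhexahydro-1-benzofuran-2(3H)-one | C=C1C(=O)O[C@@H]2C[C@@](C)(C=C)[C@H](C(=C)C)C[C@H]12 | intermediate
16 | allyl acetate | CC(=O)OCC=C | starting material
17 | diethyl oxalate | CCOC(=O)C(=O)OCC | starting material
18 | lithium enolate of allyl acetate (not isolated) | C=C(O[Li])OCC=C | intermediate
19 | 4-allyl 1-ethyl 2-oxobutanedioate | CCOC(=O)C(=O)CC(=O)OCC=C | intermediate
20 | 4-allyl 1-ethyl 2-oxo-3-(Lac-methyl)butanedioate, C3 of the diester unassigned | CCOC(=O)C(=O)C(C(=O)OCC=C)C[C@@H]1C(=O)O[C@@H]2C[C@@](C)(C=C)[C@H](C(=C)C)C[C@H]12 | intermediate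
21 | 4-ethoxy-3,4-dioxo-2-(Lac-methyl)butanoic acid (not isolated) | CCOC(=O)C(=O)C(C(=O)O)C[C@@H]1C(=O)O[C@@H]2C[C@@](C)(C=C)[C@H](C(=C)C)C[C@H]12 | intermediate
22 | ethyl 2-oxo-4-Lac-butanoate | CCOC(=O)C(=O)CC[C@@H]1C(=O)O[C@@H]2C[C@@](C)(C=C)[C@H](C(=C)C)C[C@H]12 | intermediate
23 | (1S,5S)-(−)-verbenone, (1S,5S)-4,6,6-trimethylbicyclo[3.1.1]hept-3-en-2-one | O=C1C=C(C)[C@@H]2C[C@H]1C2(C)C | starting material
24 | (1S,4R,5R)-4,6,6-trimethyl-4-vinylbicyclo[3.1.1]heptan-2-one | O=C1C[C@](C)(C=C)[C@@H]2C[C@H]1C2(C)C | intermediate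
25 | (4R,5R)-5-methyl-4-(prop-1-en-2-yl)-5-vinylcyclohex-1-en-1-yl acetate | CC(=O)OC1=CC[C@H](C(C)=C)[C@@](C)(C=C)C1 | intermediate
26 | (3R,4R)-3-methyl-4-(prop-1-en-2-yl)-3-vinylcyclohexan-1-one | O=C1C[C@](C)(C=C)[C@@H](C(C)=C)CC1 | intermediate
27 | lithium enolate of 26 (C7=C8, not isolated) | [Li]OC1=CC[C@H](C(C)=C)[C@@](C)(C=C)C1 | intermediate
28 | trimethyl{[(4R,5R)-5-methyl-4-(prop-1-en-2-yl)-5-vinylcyclohex-1-en-1-yl]oxy}silane | C[Si](C)(C)OC1=CC[C@H](C(C)=C)[C@@](C)(C=C)C1 | intermediate
29 | ethyl 2-hydroxy-2-[(4R,5R)-4-methyl-2-oxo-5-(prop-1-en-2-yl)-4-vinylcyclohexyl]-4-Lac-butanoate, C7 and C11 unassigned | CCOC(=O)C(O)(CC[C@@H]1C(=O)O[C@@H]2C[C@@](C)(C=C)[C@H](C(=C)C)C[C@H]12)C1C[C@H](C(C)=C)[C@@](C)(C=C)CC1=O | intermediate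
30 | methanesulfonate of 29 at the C11 hydroxyl (not isolated) | CCOC(=O)C(OS(C)(=O)=O)(CC[C@@H]1C(=O)O[C@@H]2C[C@@](C)(C=C)[C@H](C(=C)C)C[C@H]12)C1C[C@H](C(C)=C)[C@@](C)(C=C)CC1=O | intermediate
31 | ethyl 2-[(4R,5R)-4-methyl-2-oxo-5-(prop-1-en-2-yl)-4-vinylcyclohexylidene]-4-Lac-butanoate, E/Z mixture | CCOC(=O)C(CC[C@@H]1C(=O)O[C@@H]2C[C@@](C)(C=C)[C@H](C(=C)C)C[C@H]12)=C1C[C@H](C(C)=C)[C@@](C)(C=C)CC1=O | intermediate
32 | dilithium salt of the Z keto acid of 31 with the unit B lactone opened to its hydroxy carboxylate (not isolated) | [Li+].[Li+].[O-]C(=O)/C(CC[C@H](C(=O)[O-])[C@H]1C[C@@H](C(C)=C)[C@](C)(C=C)C[C@H]1O)=C1/C[C@H](C(C)=C)[C@@](C)(C=C)CC1=O | intermediate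
33 | (5R,6R)-7a-hydroxy-6-methyl-3-(2-Lac-ethyl)-5-(prop-1-en-2-yl)-6-vinyl-5,6,7,7a-tetrahydro-1-benzofuran-2(4H)-one, both C8 epimers | C=C[C@@]1(C)CC2(O)OC(=O)C(CC[C@@H]3C(=O)O[C@@H]4C[C@@](C)(C=C)[C@H](C(=C)C)C[C@H]34)=C2C[C@@H]1C(=C)C | intermediate
34 | sodium (Z)-2-[(2S,4R,5R)-2-hydroxy-4-methyl-5-(prop-1-en-2-yl)-4-vinylcyclohexylidene]-4-Lac-butanoate (not isolated) | [Na+].[O-]C(=O)/C(CC[C@@H]1C(=O)O[C@@H]2C[C@@](C)(C=C)[C@H](C(=C)C)C[C@H]12)=C1/C[C@H](C(C)=C)[C@@](C)(C=C)C[C@@H]1O | intermediate
35 | (5R,6R,7aS)-6-methyl-3-(2-Lac-ethyl)-5-(prop-1-en-2-yl)-6-vinyl-5,6,7,7a-tetrahydro-1-benzofuran-2(4H)-one, the C8 epimer of the target | C=C[C@@]1(C)C[C@@H]2OC(=O)C(CC[C@@H]3C(=O)O[C@@H]4C[C@@](C)(C=C)[C@H](C(=C)C)C[C@H]34)=C2C[C@@H]1C(=C)C | intermediate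
36 | (5R,6R,7aR)-6-methyl-3-(2-Lac-ethyl)-5-(prop-1-en-2-yl)-6-vinyl-5,6,7,7a-tetrahydro-1-benzofuran-2(4H)-one, CNP0332736.1 | C=C[C@@]1(C)C[C@H]2OC(=O)C(CC[C@@H]3C(=O)O[C@@H]4C[C@@](C)(C=C)[C@H](C(=C)C)C[C@H]34)=C2C[C@@H]1C(=C)C | target

**Count and risks**

Total: 19 steps. Longest linear sequence: 14 steps (steps 1 to 7, 9, 10 and 15 to 19, from verbenone 1).

Step 17 is the most likely to fail. The E isomer of 31 may not be funnelled into the cyclisation, because its ester cannot be reached by the C8 hydrate and base-mediated E/Z interconversion may be slower than unselective saponification or conjugate addition of hydroxide. The fallback sets out from aldol adduct 29 and uses acid instead of the mesylate route: p-TsOH·H2O (cat.) in refluxing benzene with removal of water should give, by enol lactonisation through the C8 enol and dehydration, the dienolide (5R,6R)-6-methyl-3-(2-Lac-ethyl)-5-(prop-1-en-2-yl)-6-vinyl-5,6-dihydro-1-benzofuran-2(4H)-one F1, in which the ring itself fixes the C7=C11 geometry. Opening of the enol lactone of F1 with LiOH in THF–H2O and acidification should then give hydroxybutenolide 33, where the route is rejoined.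

Step 15 comes second. The Lewis acid may trigger ene-type or hydrochlorination side reactions at the isopropenyl groups, or desilylate the enol ether before the C–C bond forms. The fallback sets out from ketone 26 and avoids any Lewis acid: kinetic deprotonation with LiN(i-Pr)2 at −78 °C to lithium enolate 27, addition of keto ester 22 at −78 °C and a cold acetic acid quench (directed lithium aldol addition) should give the same adduct 29, where the route is rejoined. This fallback makes no new compound (F0).

Step 9 comes third. Addition of the hindered, highly stabilised donor may be slow or reversible, and the C11' selectivity would erode if the adduct re-equilibrated during a long reaction. The fallback sets out from α-methylene lactone 15 and replaces steps 8 to 10 by a stoichiometric azaenolate addition with a separate kinetic protonation. Ethyl 2-(2,2-dimethylhydrazinylidene)propanoate F2, made from ethyl pyruvate and N,N-dimethylhydrazine, is deprotonated with LiN(i-Pr)2 at −78 °C and added to 15. The resulting lactone enolate is quenched at −78 °C with 2,6-di-tert-butylphenol from the convex face to give ethyl 2-(2,2-dimethylhydrazinylidene)-4-Lac-butanoate F3. Hydrolysis of the hydrazone with aqueous Cu(OAc)2 in THF should return keto ester 22, where the route is rejoined.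

Further compounds
F1 | step 17 | (5R,6R)-6-methyl-3-(2-Lac-ethyl)-5-(prop-1-en-2-yl)-6-vinyl-5,6-dihydro-1-benzofuran-2(4H)-one | C=C[C@@]1(C)C=C2OC(=O)C(CC[C@@H]3C(=O)O[C@@H]4C[C@@](C)(C=C)[C@H](C(=C)C)C[C@H]34)=C2C[C@@H]1C(=C)C
F0 | step 15 | none | none
F2 | step 9 | ethyl 2-(2,2-dimethylhydrazinylidene)propanoate | CCOC(=O)C(C)=NN(C)C
F3 | step 9 | ethyl 2-(2,2-dimethylhydrazinylidene)-4-Lac-butanoate | CCOC(=O)C(CC[C@@H]1C(=O)O[C@@H]2C[C@@](C)(C=C)[C@H](C(=C)C)C[C@H]12)=NN(C)C
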